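The nucleophile is the reagent to count first in Tuesday's and Sunday's flasks.

| setting | Tuesday's | Sunday's |
|---|---|---|
| solid electrophile | 0.25 M | 0.25 M |
| nucleophile | 0.300 M | 0.600 M |
| protic impurity | 0.0750 M | 0.0750 M |
| time | 25 h | 25 h |

    electrophile + nucleophile → acid set free + product (k1 = 0.73 M⁻¹ h⁻¹)
    nucleophile + acid set free ⇌ protonated nucleophile, settled at all times (K2 = 150 M⁻¹)
    electrophile ⇌ dormant form (K3 = 0.61, k3 = 0.56 h⁻¹)
    nucleophile + protic impurity → quenched reagent (k4 = 0.13 M⁻¹ h⁻¹)
    solid electrophile ⇌ electrophile, rate k5*(cs5 - [electrophile]) while solid is left; crystals form when [electrophile] > cs5 (cs5 = 0.17 M, k5 = 0.24 h⁻¹)

- solid, in amounts per volume of the solution: solid electrophile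
- at the start none of the solid electrophile is in solution
- what has only dissolved of solid electrophile counts as not reacted
- what has gone from electrophile into another species counts as reacted, even if it can come back
- run time (Tuesday's): 25 h

- part of the solid electrophile that has reacted (what has only dissolved counts as not reacted) at the end, Tuesday's
- part of the solid electrophile that has reacted (what has only dissolved counts as not reacted) at the end, Sunday's
- what raising the concentration of nucleophile from its lowest to its highest value here does to the part of the solid electrophile that has reacted (what has only dissolved counts as not reacted) (changes below 5 percentage points count as none) (no change / it falls / it rises)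

Take Tuesday's flask in two extreme versions. In the generous one, c(nucleophile) stays at its charge, so the electrophile has a pseudo-first-order half-life of 3.2 h, and the solid feeds it with a half-time of 2.89 h. The run of 25 h is far longer than either, so nearly all of the charge reacts.

In the strict version, each acid set free takes a nucleophile at once, since K2 times c(nucleophile) is 45, far above one. Each product then costs two nucleophile, and the nucleophile becomes the limiting reagent, allowing product of 60.0% of the solid.

Now put that answer back in. A nucleophile drained by the end averages about 0.150 M, half its charge, so the impurity quenches about 0.0366 M. What remains gives 52.7%, the two-for-one ceiling: nucleophile not quenched, divided by two, over the solid charged.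

The unconverted rest balances quickly, with a relaxation half-life of 0.469 h, and 37.9% of it sits dormant and counts as reacted. So the strict Tuesday's flask gives 70.6%. Between the generous and the strict version, that is the figure I commit to for Tuesday's flask.

For Sunday's flask the same two rounds give a ceiling of 105%, above the whole charge. I expect a clear rise but commit to no figure.

The forecast said 73% for Tuesday's, more than my 70.6%, and 92% for Sunday's, with the trend it rises, since “the freed acid locks up a second nucleophile for each product formed”.

The simulation gives 72.3% for Tuesday's and 92.6% for Sunday's, a change of 20 percentage points: it rises. Tuesday's flask ends with product at 55.2% and dormant form at 17.1%. With its quenched reagent of 0.0234 M, less than my 0.0366 M, the ceiling reads 55.3%, level with that product. With 0.0449 M quenched, Sunday's ceiling reads 111%, and that flask ends with product at 87.7% and 21% of its nucleophile still free.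

(The constants used here were drawn at random within sensible limits; what happens was integrated by code.)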